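Ring A is built rather than decorated. The route rests on disconnecting C8–C8a, C6–C7 and C4a–C8a: heating a 3-alkoxycyclobutenone with a methoxyalkyne that carries the (R)-lavandulyl chain should deliver, in one pericyclic cascade, the whole phloroglucinol nucleus. The step exploits the pattern of ring A, in which C8 lies between the C7 methoxy group and O1 while the third oxygen sits at C5. The alkyne supplies C7(OMe)–C8(lavandulyl), the ketene carbonyl becomes the only free phenol (O1), and the enol-ether oxygen becomes O5, worn as a MOM ether. Acylation at C4a, chalcone formation, ring C closure, catalytic resolution at C2 and one acidic deprotection finish the synthesis.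

Key step: step 8

Remark: (R)-lavandulyl stands for (2R)-5-methyl-2-(prop-1-en-2-yl)hex-4-en-1-yl, flavonoid numbering is used from the key step on, and every compound marked as starting material is taken to be a catalogue item.

Step 1
Reactants: 1 cyclobutane-1,3-dione
Product: 2 3-(methoxymethoxy)cyclobut-2-en-1-one
Conditions: MOMCl, i-Pr2NEt, CH2Cl2, 0 °C
Reagents that add atoms: chloromethyl methyl ether (MOMCl), COCCl
Why: O-Alkylation of a cyclic 1,3-diketone enolate (Williamson-type enol ether synthesis): the dione is strongly acidic and readily enolised, and the hard electrophile MOMCl should react at oxygen to give the vinylogous ester whose oxygen later becomes O5, already masked by a group that falls together with the ring B acetals.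

Step 2
Reactants: 3 (4S)-4-benzyl-1,3-oxazolidin-2-one; 4 3-methylbut-2-enoyl chloride
Product: 5 (4S)-4-benzyl-3-(3-methylbut-2-enoyl)-1,3-oxazolidin-2-one
Conditions: n-BuLi, THF, −78 °C; then 4, −78 → 0 °C
Reagents that add atoms: none
Why: N-Acylation of the lithiated Evans oxazolidinone with an acid chloride is a standard reaction that needs no amine base and therefore keeps the double bond in conjugation.

Step 3
Reactants: 5 (4S)-4-benzyl-3-(3-methylbut-2-enoyl)-1,3-oxazolidin-2-one; 6 prenyl bromide (1-bromo-3-methylbut-2-ene)
Product: 8 (4S)-4-benzyl-3-[(2S)-5-methyl-2-(prop-1-en-2-yl)hex-4-enoyl]-1,3-oxazolidin-2-one, via sodium dienolate 7 (not isolated)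
Conditions: NaN(SiMe3)2, THF, −78 °C; then 6, −78 → −30 °C
Reagents that add atoms: none
Why: Evans asymmetric alkylation in its deconjugative variant: γ-deprotonation gives the sodium-chelated (Z)-dienolate 7, which is alkylated at the α-carbon on the face away from the benzyl group, so that the auxiliary sets the (2S) centre (the later C2'' of the side chain) while the double bond moves into the isopropenyl position.

Step 4
Reactants: 8 (4S)-4-benzyl-3-[(2S)-5-methyl-2-(prop-1-en-2-yl)hex-4-enoyl]-1,3-oxazolidin-2-one
Product: 9 (S)-lavandulol [(2S)-5-methyl-2-(prop-1-en-2-yl)hex-4-en-1-ol]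
Conditions: LiBH4, H2O (1 equiv), Et2O, 0 °C
Reagents that add atoms: none
Why: Reductive removal of the auxiliary with LiBH4 (hydride attack at the exocyclic imide carbonyl) gives the primary alcohol without base-induced epimerisation or reconjugation and leaves both alkenes untouched.

Step 5
Reactants: 9 (S)-lavandulol
Product: 10 (S)-lavandulyl triflate [(2S)-5-methyl-2-(prop-1-en-2-yl)hex-4-en-1-yl trifluoromethanesulfonate]
Conditions: Tf2O, 2,6-lutidine, CH2Cl2, −78 °C; cold filtration, used at once
Reagents that add atoms: trifluoromethanesulfonic anhydride, O=S(=O)(OS(=O)(=O)C(F)(F)F)C(F)(F)F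
Why: O-Sulfonylation of a primary alcohol with Tf2O and a hindered pyridine base; the triflate is chosen because it lets the following SN2 reaction at a β-branched carbon run cold, and it is not stored, to forestall ionisation assisted by the homoallylic double bond.

Step 6
Reactants: 11 trichloroethylene
Product: 13 (E)-1,2-dichloro-1-methoxyethene, via dichloroethyne 12 (not isolated)
Conditions: KOMe (1.2 equiv), THF, −40 °C → rt, N2; distillation
Reagents that add atoms: potassium methoxide, C[O-].[K+]
Why: Dehydrochlorination to 12 followed by anti addition of methanol under methoxide catalysis (net vinylic substitution by elimination–addition) is the established entry to 1,2-dichlorovinyl ethers, and the hazardous 12 is consumed as it forms in a closed inert system.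

Step 7
Reactants: 13 (E)-1,2-dichloro-1-methoxyethene; 10 (S)-lavandulyl triflate
Product: 16 (4R)-1-methoxy-7-methyl-4-(prop-1-en-2-yl)oct-6-en-1-yne, via chloro(methoxy)ethyne 14 (not isolated), via lithium methoxyacetylide 15 (not isolated)
Conditions: 13 (1.5 equiv), n-BuLi (3.0 equiv), THF, −78 → −40 °C; then 10, DMPU, −78 → 0 °C; filtration through basic Al2O3
Reagents that add atoms: none
Why: Dehydrochlorination to 14 and chlorine–lithium exchange give acetylide 15, a slim sp nucleophile that displaces the primary triflate by SN2 (acetylide alkylation) without touching the neighbouring stereocentre, whose descriptor changes from S to R only through the priority rules.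

Step 8
Reactants: 2 3-(methoxymethoxy)cyclobut-2-en-1-one; 16 (4R)-1-methoxy-7-methyl-4-(prop-1-en-2-yl)oct-6-en-1-yne
Product: 21 2-[(R)-lavandulyl]-3-methoxy-5-(methoxymethoxy)phenol, via vinylketene 17 (not isolated), via vinylcyclobutenone 18 (not isolated), via dienylketene 19 (not isolated), via cyclohexadienone 20 (not isolated)
Conditions: 2 (1.5 equiv, two portions), toluene, base-washed sealed tube, 80 °C then 110 °C; crude product K2CO3, MeOH, rt (returns phenol captured as an ester by 17)
Reagents that add atoms: none
Why: Thermal 4π-electrocyclic opening of 2 gives (1-alkoxyvinyl)ketene 17, whose carbonyl carbon is attacked by the nucleophilic, lavandulyl-bearing carbon of ynol ether 16 in a regiospecific [2+2] cycloaddition that forms C8–C8a and C6–C7 and gives 4-vinylcyclobutenone 18. A second 4π opening gives dienylketene 19, and ring A, a six-membered carbocycle, closes by disrotatory 6π-electrocyclisation (C4a–C8a) to dienone 20, which tautomerises to phenol 21. The closest known reaction type is the Danheiser benzannulation of 3-alkyl- and 3-arylcyclobutenones with alkoxyalkynes; an oxygen substituent at C3 of the four-membered ring is the less charted variable, but it is only cross-conjugated to the ketene and makes the diene terminus more nucleophilic, which should help the last closure. No lasting stereocentre is created (C4 of 18 is erased on ring opening) and the side-chain centre is a spectator. The one selectivity required is the orientation of the ketene–alkyne cycloaddition, and it is secured by the polarisation that the methoxy group imposes on the triple bond, so that C8 ends between C7–OMe and the only free hydroxyl, O1, while O5 arrives protected. A methyl ynol ether cannot fragment by retro-ene loss of an alkene, and 110 °C lies far below the onset of a Cope rearrangement of the 1,5-diene in the side chain.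

Step 9
Reactants: 21 2-[(R)-lavandulyl]-3-methoxy-5-(methoxymethoxy)phenol
Product: 23 2-hydroxy-3-[(R)-lavandulyl]-4-methoxy-6-(methoxymethoxy)benzaldehyde, via salicyl alcohol 22 (not isolated)
Conditions: MgCl2, Et3N, (CH2O)n, THF, reflux; aq. NH4Cl
Reagents that add atoms: formaldehyde (from paraformaldehyde), C=O
Why: Casnati–Skattebøl ortho-formylation: the magnesium-bound phenol delivers formaldehyde to its ortho carbon only, C4a is the single free ortho position (C6, para to the hydroxyl, stays untouched), and alcohol 22 is oxidised in situ by a second formaldehyde through Oppenauer-type hydride transfer.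

Step 10
Reactants: 23 2-hydroxy-3-[(R)-lavandulyl]-4-methoxy-6-(methoxymethoxy)benzaldehyde
Product: 24 2-(1-hydroxyethyl)-6-[(R)-lavandulyl]-5-methoxy-3-(methoxymethoxy)phenol (both carbinol epimers)
Conditions: MeMgBr (3 equiv), THF, 0 °C; aq. NH4Cl; used crude
Reagents that add atoms: methylmagnesium bromide, C[Mg]Br
Why: Grignard addition to the aldehyde after deprotonation of the phenol installs C3 of the future ring C, and the carbinol centre, formed as a mixture, is erased in the next step.

Step 11
Reactants: 24 2-(1-hydroxyethyl)-6-[(R)-lavandulyl]-5-methoxy-3-(methoxymethoxy)phenol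
Product: 25 1-{2-hydroxy-3-[(R)-lavandulyl]-4-methoxy-6-(methoxymethoxy)phenyl}ethan-1-one
Conditions: MnO2, CH2Cl2, rt
Reagents that add atoms: none
Why: MnO2 oxidation is selective for the benzylic alcohol, spares the isolated alkenes and the acetal, and gives a ketone stabilised by hydrogen bonding to the O1 phenol.

Step 12
Reactants: 26 2,4-dihydroxy-5-methoxybenzaldehyde
Product: 27 5-methoxy-2,4-bis(methoxymethoxy)benzaldehyde
Conditions: NaH, MOMCl, DMF, 0 °C → rt
Reagents that add atoms: chloromethyl methyl ether (MOMCl), COCCl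
Why: Double Williamson-type O-alkylation of the phenoxides with MOMCl, for which NaH is used because the 2-hydroxyl is hydrogen-bonded to the aldehyde.

Step 13
Reactants: 25 1-{2-hydroxy-3-[(R)-lavandulyl]-4-methoxy-6-(methoxymethoxy)phenyl}ethan-1-one; 27 5-methoxy-2,4-bis(methoxymethoxy)benzaldehyde
Product: 28 (E)-2'-hydroxy-3'-[(R)-lavandulyl]-4',5-dimethoxy-2,4,6'-tris(methoxymethoxy)chalcone
Conditions: KOH, EtOH, rt
Reagents that add atoms: none
Why: Claisen–Schmidt condensation (aldol addition and E1cB dehydration) of a methyl ketone with a non-enolisable aldehyde gives the (E)-chalcone, and all protecting groups are stable to base.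

Step 14
Reactants: 28 (E)-2'-hydroxy-3'-[(R)-lavandulyl]-4',5-dimethoxy-2,4,6'-tris(methoxymethoxy)chalcone
Product: 29 8-[(R)-lavandulyl]-7,5'-dimethoxy-5,2',4'-tris(methoxymethoxy)flavanone (both C2 epimers)
Conditions: NaOAc, EtOH, reflux
Reagents that add atoms: none
Why: Intramolecular oxa-Michael addition (6-endo-trig) of O1, the only free phenol, closes ring C with unambiguous regiochemistry; the 6'-alkoxy group twists the enone out of conjugation and favours the closed form, and C2 forms as both epimers because the remote side-chain centre exerts no control.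

Step 15
Reactants: 29 8-[(R)-lavandulyl]-7,5'-dimethoxy-5,2',4'-tris(methoxymethoxy)flavanone (both C2 epimers)
Product: 30 (2S)-8-[(R)-lavandulyl]-7,5'-dimethoxy-5,2',4'-tris(methoxymethoxy)flavanone
Conditions: Cp*RhCl[(R,R)-TsDPEN] (1 mol %), HCO2H/Et3N (5:2), EtOAc, rt, stopped near half conversion; chromatography
Reagents that add atoms: none
Why: Kinetic resolution by Noyori–Ikariya asymmetric transfer hydrogenation: the (R,R)-catalyst imposes the (4R) alcohol configuration, which coincides with the substrate's preference for cis-2,4 reduction only in the (2R)-epimer, so this epimer should be reduced to a polar flavan-4-ol while the (2S)-ketone 30 stays behind and is separated by chromatography.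

Step 16
Reactants: 30 (2S)-8-[(R)-lavandulyl]-7,5'-dimethoxy-5,2',4'-tris(methoxymethoxy)flavanone
Product: 31 (2S)-5,2',4'-trihydroxy-7,5'-dimethoxy-8-[(R)-lavandulyl]flavanone (CNP0104733.2)
Conditions: 3 M aq. HCl, MeOH, 40 °C
Reagents that add atoms: none
Why: Acid-catalysed transacetalisation to methanol removes the three phenolic MOM groups in one operation; the aryl methyl ethers are inert, the side chain at C8 has no free ortho hydroxyl that could add to its alkenes, and the absence of base avoids epimerisation of C2 through the chalcone.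

Compound list
1 | cyclobutane-1,3-dione | O=C1CC(=O)C1 | starting material
2 | 3-(methoxymethoxy)cyclobut-2-en-1-one | COCOC1=CC(=O)C1 | intermediate
3 | (4S)-4-benzyl-1,3-oxazolidin-2-one | O=C1N[C@@H](Cc2ccccc2)CO1 | starting material
4 | 3-methylbut-2-enoyl chloride | CC(C)=CC(=O)Cl | starting material
5 | (4S)-4-benzyl-3-(3-methylbut-2-enoyl)-1,3-oxazolidin-2-one | CC(C)=CC(=O)N1[C@@H](Cc2ccccc2)COC1=O | intermediate
6 | prenyl bromide (1-bromo-3-methylbut-2-ene) | CC(C)=CCBr | starting material
7 | sodium (Z)-dienolate of 5 | C=C(C)/C=C(\[O-])N1[C@@H](Cc2ccccc2)COC1=O.[Na+] | intermediate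
8 | (4S)-4-benzyl-3-[(2S)-5-methyl-2-(prop-1-en-2-yl)hex-4-enoyl]-1,3-oxazolidin-2-one | C=C(C)[C@H](CC=C(C)C)C(=O)N1[C@@H](Cc2ccccc2)COC1=O | intermediate
9 | (S)-lavandulol | C=C(C)[C@H](CC=C(C)C)CO | intermediate
10 | (S)-lavandulyl triflate | C=C(C)[C@H](CC=C(C)C)COS(=O)(=O)C(F)(F)F | intermediate
11 | trichloroethylene | ClC=C(Cl)Cl | starting material
12 | dichloroethyne | ClC#CCl | intermediate
13 | (E)-1,2-dichloro-1-methoxyethene | CO/C(Cl)=C\Cl | intermediate
14 | chloro(methoxy)ethyne | COC#CCl | intermediate
15 | lithium methoxyacetylide | COC#C[Li] | intermediate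
16 | (4R)-1-methoxy-7-methyl-4-(prop-1-en-2-yl)oct-6-en-1-yne | C=C(C)[C@H](CC=C(C)C)CC#COC | intermediate
17 | [1-(methoxymethoxy)vinyl]ketene, 3-(methoxymethoxy)buta-1,3-dien-1-one | C=C(OCOC)C=C=O | intermediate
18 | 2-[(R)-lavandulyl]-3-methoxy-4-[1-(methoxymethoxy)vinyl]cyclobut-2-en-1-one (C4 undefined, transient) | C=C(C)[C@H](CC=C(C)C)CC1=C(OC)C(C(=C)OCOC)C1=O | intermediate
19 | 2-[(R)-lavandulyl]-3-methoxy-5-(methoxymethoxy)hexa-1,3,5-trien-1-one, ketene and vinyl groups cis on the central double bond | C=C(C)[C@H](CC=C(C)C)CC(=C=O)/C(OC)=C\C(=C)OCOC | intermediate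
20 | 2-[(R)-lavandulyl]-3-methoxy-5-(methoxymethoxy)cyclohexa-2,4-dien-1-one | C=C(C)[C@H](CC=C(C)C)CC1=C(OC)C=C(OCOC)CC1=O | intermediate
21 | 2-[(R)-lavandulyl]-3-methoxy-5-(methoxymethoxy)phenol | C=C(C)[C@H](CC=C(C)C)Cc1c(OC)cc(OCOC)cc1O | intermediate
22 | 2-(hydroxymethyl)-6-[(R)-lavandulyl]-5-methoxy-3-(methoxymethoxy)phenol | C=C(C)[C@H](CC=C(C)C)Cc1c(OC)cc(OCOC)c(CO)c1O | intermediate
23 | 2-hydroxy-3-[(R)-lavandulyl]-4-methoxy-6-(methoxymethoxy)benzaldehyde | C=C(C)[C@H](CC=C(C)C)Cc1c(OC)cc(OCOC)c(C=O)c1O | intermediate
24 | 2-(1-hydroxyethyl)-6-[(R)-lavandulyl]-5-methoxy-3-(methoxymethoxy)phenol (carbinol epimers) | C=C(C)[C@H](CC=C(C)C)Cc1c(OC)cc(OCOC)c(C(C)O)c1O | intermediate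
25 | 1-{2-hydroxy-3-[(R)-lavandulyl]-4-methoxy-6-(methoxymethoxy)phenyl}ethan-1-one | C=C(C)[C@H](CC=C(C)C)Cc1c(OC)cc(OCOC)c(C(C)=O)c1O | intermediate
26 | 2,4-dihydroxy-5-methoxybenzaldehyde | O=Cc1cc(OC)c(O)cc1O | starting material
27 | 5-methoxy-2,4-bis(methoxymethoxy)benzaldehyde | O=Cc1cc(OC)c(OCOC)cc1OCOC | intermediate
28 | (E)-2'-hydroxy-3'-[(R)-lavandulyl]-4',5-dimethoxy-2,4,6'-tris(methoxymethoxy)chalcone | C=C(C)[C@H](CC=C(C)C)Cc1c(OC)cc(OCOC)c(C(=O)/C=C/c2cc(OC)c(OCOC)cc2OCOC)c1O | intermediate
29 | 8-[(R)-lavandulyl]-7,5'-dimethoxy-5,2',4'-tris(methoxymethoxy)flavanone (both C2 epimers) | C=C(C)[C@H](CC=C(C)C)Cc1c(OC)cc(OCOC)c2c1OC(c1cc(OC)c(OCOC)cc1OCOC)CC2=O | intermediate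
30 | (2S)-8-[(R)-lavandulyl]-7,5'-dimethoxy-5,2',4'-tris(methoxymethoxy)flavanone | C=C(C)[C@H](CC=C(C)C)Cc1c(OC)cc(OCOC)c2c1O[C@H](c1cc(OC)c(OCOC)cc1OCOC)CC2=O | intermediate
31 | (2S)-5,2',4'-trihydroxy-7,5'-dimethoxy-8-[(R)-lavandulyl]flavanone (CNP0104733.2) | C=C(C)[C@H](CC=C(C)C)Cc1c(OC)cc(O)c2c1O[C@H](c1cc(OC)c(O)cc1O)CC2=O | target

Total step count: 16. Longest linear sequence: 13 steps (steps 2–5, 7–11 and 13–16, from 3 and 4 to 31).

Steps most likely to fail

1. Step 8.
- Risk: the vinylogous-ester stabilisation of 2 may raise the temperature of the first ring opening. Ketene oligomerisation, thermal loss or transfer of the MOM group, capture of the ketene by the newly formed phenol, or stalling at the four-membered stage could then compete with the cascade.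
- Fallback (sets out from 10, comes back at 21): ring A is taken from the aromatic pool and the side chain is attached by directed ortho-metalation. 5-Methoxyresorcinol F1 is monosilylated (i-Pr3SiCl, imidazole, DMF) to 3-methoxy-5-(triisopropylsilyloxy)phenol F2 and carbamoylated (Et2NCOCl, K2CO3, MeCN) to the aryl diethylcarbamate F3. s-BuLi/TMEDA (THF, −78 °C) removes the proton between the carbamate and the methoxy group, since the bulky silyl ether shields the other two positions. Quenching in the same flask with triflate 10 gives the lavandulyl arene F4. n-Bu4NF frees the C5 phenol F5, MOMCl/i-Pr2NEt gives the MOM ether F6, and LiAlH4 (THF) cleaves the carbamate to return 21.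

2. Step 7.
- Risk: E2 elimination through the allylic tertiary hydrogen next to the reacting carbon, ionisation of the triflate with participation of the homoallylic double bond, and hydration of the ynol ether during isolation may all compete with substitution.
- Fallback (sets out from 9, comes back at 16): the chain is extended with a soft nucleophile and the triple bond is made by elimination. Appel iodination (I2, PPh3, imidazole) gives (S)-lavandulyl iodide F7. Sodium dimethyl malonate (NaH, THF/DMF, 60 °C) gives the alkylated malonate F8. Krapcho demethoxycarbonylation (LiCl, H2O, DMSO, 150 °C) gives the methyl ester F9. LiN(i-Pr)2 followed by ClP(O)(OEt)2 gives the ketene acetal phosphate F10, and t-BuLi (2 equiv, THF, −78 °C) eliminates diethyl phosphate to return 16.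

3. Step 15.
- Risk: hydride transfer to a carbonyl group crowded by the peri MOM ether may be slow and may discriminate poorly between the epimers. Amine-induced ring opening and reclosure may also erode the configurational purity of the remaining ketone.
- Fallback (sets out from 29, comes back at 30): because the side-chain centre is fixed, 29 is a pair of diastereomers. It is separated physically by preparative HPLC on a cellulose-based chiral phase to give 30 directly. The (2R)-flavanone epimer F11 is re-equilibrated through chalcone 28 (NaOAc, EtOH, reflux) to 29 and recycled.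

Further compounds
F1 | step 8 | 5-methoxyresorcinol (bought) | COc1cc(O)cc(O)c1
F2 | step 8 | 3-methoxy-5-(triisopropylsilyloxy)phenol | COc1cc(O)cc(O[Si](C(C)C)(C(C)C)C(C)C)c1
F3 | step 8 | 3-methoxy-5-(triisopropylsilyloxy)phenyl N,N-diethylcarbamate | CCN(CC)C(=O)Oc1cc(OC)cc(O[Si](C(C)C)(C(C)C)C(C)C)c1
F4 | step 8 | 2-[(R)-lavandulyl]-3-methoxy-5-(triisopropylsilyloxy)phenyl N,N-diethylcarbamate | C=C(C)[C@H](CC=C(C)C)Cc1c(OC)cc(O[Si](C(C)C)(C(C)C)C(C)C)cc1OC(=O)N(CC)CC
F5 | step 8 | 5-hydroxy-2-[(R)-lavandulyl]-3-methoxyphenyl N,N-diethylcarbamate | C=C(C)[C@H](CC=C(C)C)Cc1c(OC)cc(O)cc1OC(=O)N(CC)CC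
F6 | step 8 | 2-[(R)-lavandulyl]-3-methoxy-5-(methoxymethoxy)phenyl N,N-diethylcarbamate | C=C(C)[C@H](CC=C(C)C)Cc1c(OC)cc(OCOC)cc1OC(=O)N(CC)CC
F7 | step 7 | (S)-lavandulyl iodide, (3S)-3-(iodomethyl)-2,6-dimethylhepta-1,5-diene | C=C(C)[C@H](CC=C(C)C)CI
F8 | step 7 | dimethyl 2-[(2R)-5-methyl-2-(prop-1-en-2-yl)hex-4-en-1-yl]malonate | C=C(C)[C@H](CC=C(C)C)CC(C(=O)OC)C(=O)OC
F9 | step 7 | methyl (4S)-7-methyl-4-(prop-1-en-2-yl)oct-6-enoate | C=C(C)[C@H](CC=C(C)C)CCC(=O)OC
F10 | step 7 | diethyl (4R)-1-methoxy-7-methyl-4-(prop-1-en-2-yl)octa-1,6-dien-1-yl phosphate | C=C(C)[C@H](CC=C(C)C)CC=C(OC)OP(=O)(OCC)OCC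
F11 | step 15 | (2R)-8-[(R)-lavandulyl]-7,5'-dimethoxy-5,2',4'-tris(methoxymethoxy)flavanone | C=C(C)[C@H](CC=C(C)C)Cc1c(OC)cc(OCOC)c2c1O[C@@H](c1cc(OC)c(OCOC)cc1OCOC)CC2=O
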